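**Plan**
1. Tetralone numbering: C1 ketone, C2, C3 carbinol, C4, C4a, C5 pyronyl, C6 phenyl, C7 H, C8 OH, C8a. Ring A is the benzene ring and ring B the cyclohexanone. After the protecting groups, the cuts are C8–O (back to C8–B), then C7–C8 and C4a–C8a together, with CO2 restored as a lactone bridge from C4a to C7.
2. Enabling feature: C4a (alkyl), C5 (pyronyl), C6 (phenyl) and C7 (H) of ring A are C6, C5, C4 and C3 of a 2-pyrone. C8 and C8a are the two carbons of an alkyne, and C4–C3–C2–C1 is a four-atom tether between them, so one cycloaddition with CO2 loss makes ring A and closes ring B.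
3. Earlier cuts: C1–C8a (aldehyde plus boryl acetylide), C5–C6 and the lactone C–O of the central pyrone (Michael addition and lactonisation with ethyl phenylpropiolate), and C4a–C5 (acylation of a lithiated methylpyrone by a glutarate ester).
4. Forward order: glutarate chain, union with the outer pyrone, central pyrone ring, alkyne at C1, rings A and B in one step, C8–B to C8–OH, then the two deprotections.
5. Stereochemistry: C3 is the only stereocentre. It comes from alkaloid-catalysed methanolysis of the prochiral anhydride, and the two chain ends are then told apart chemically. The alkynylation carbinol and the cycloadduct bridgeheads are erased later.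

Key step: step 11

Assumption: the quinine-series catalyst (DHQ)2AQN is taken to open 1 to the (R)-half ester 2, by analogy with 3-alkylglutaric anhydrides; the sign of rotation of 2, a known statin building block, checks this, and the pseudoenantiomer (DHQD)2AQN would be used if the sense were opposite.

**Step 1**
Reactants: 1 3-(tert-butyldimethylsilyloxy)glutaric anhydride
Product: 2 (3R)-3-(tert-butyldimethylsilyloxy)-5-methoxy-5-oxopentanoic acid
Conditions: MeOH (10 equiv), hydroquinine anthraquinone-1,4-diyl diether [(DHQ)2AQN] (0.3 equiv), Et2O, −40 °C; dilute HCl wash removes the catalyst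
Reagents that add atoms: methanol, CO
Why: Alkaloid-catalysed enantioselective alcoholysis (general-base desymmetrisation) of a prochiral 3-substituted glutaric anhydride directs methanol to one of the two enantiotopic carbonyl groups and so fixes the future C3 as R in 2.

**Step 2**
Reactants: 2 (3R)-3-(tert-butyldimethylsilyloxy)-5-methoxy-5-oxopentanoic acid
Product: 3 methyl (3R)-3-(tert-butyldimethylsilyloxy)-5-hydroxypentanoate
Conditions: BH3·SMe2 (1.5 equiv), THF, 0 °C to rt; aqueous work-up, used at once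
Reagents that add atoms: none
Why: Chemoselective borane reduction of a carboxylic acid beside a methyl ester leaves the ester, the silyl ether and the stereocentre untouched, and immediate use forestalls lactonisation of the hydroxy ester.

**Step 3**
Reactants: 3 methyl (3R)-3-(tert-butyldimethylsilyloxy)-5-hydroxypentanoate
Product: 4 methyl (3R)-3-(tert-butyldimethylsilyloxy)-5-(triethylsilyloxy)pentanoate
Conditions: Et3SiCl, imidazole, CH2Cl2, 0 °C
Reagents that add atoms: chlorotriethylsilane, CC[Si](Cl)(CC)CC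
Why: Routine silylation of a primary alcohol gives a triethylsilyl ether that withstands enolate and carbonate bases and can later be removed by mild acid beside the secondary tert-butyldimethylsilyl ether.

**Step 4**
Reactants: 5 4-hydroxy-6-methyl-2H-pyran-2-one
Product: 6 4-(benzyloxy)-6-methyl-2H-pyran-2-one
Conditions: BnBr, K2CO3, DMF, rt to 50 °C
Reagents that add atoms: benzyl bromide, BrCc1ccccc1
Why: Williamson-type O-alkylation of the acidic vinylogous carboxylic acid OH at C4 removes the acidic proton for the carbanion chemistry and installs a group that leaves by neutral hydrogenolysis at the end.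

**Step 5**
Reactants: 6 4-(benzyloxy)-6-methyl-2H-pyran-2-one; 4 methyl (3R)-3-(tert-butyldimethylsilyloxy)-5-(triethylsilyloxy)pentanoate
Product: 8 4-(benzyloxy)-6-[(4R)-4-(tert-butyldimethylsilyloxy)-2-oxo-6-(triethylsilyloxy)hexyl]-2H-pyran-2-one, via lithiated benzyloxypyrone 7 (not isolated)
Conditions: 6 (2.2 equiv), LiN(i-Pr)2 (2.1 equiv), THF, −78 °C; then 4 (1 equiv), −78 to −30 °C; AcOH quench
Reagents that add atoms: none
Why: In this Claisen-type acylation the extended enolate from deprotonation of the C6 methyl group attacks the methyl ester, and the second equivalent of anion deprotonates the more acidic product, which shields the new ketone from over-addition and from β-elimination of the silyloxy group.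

**Step 6**
Reactants: 8 4-(benzyloxy)-6-[(4R)-4-(tert-butyldimethylsilyloxy)-2-oxo-6-(triethylsilyloxy)hexyl]-2H-pyran-2-one; 9 ethyl 3-phenylpropiolate
Product: 11 5-[4-(benzyloxy)-2-oxo-2H-pyran-6-yl]-6-[(2R)-2-(tert-butyldimethylsilyloxy)-4-(triethylsilyloxy)butyl]-4-phenyl-2H-pyran-2-one, via Michael adduct 10 (not isolated)
Conditions: 9 (1.5 equiv), Cs2CO3 (0.5 equiv), DMF, rt to 60 °C
Reagents that add atoms: none
Why: Michael addition of the doubly activated methylene (between ketone and pyronyl) to the β-carbon of the arylpropiolate, then lactonisation of the ketone enolate oxygen onto the ethyl ester, is the classical 2-pyrone synthesis from benzyl-type ketones or β-dicarbonyl compounds; E and Z adducts equilibrate through the dienolate, and the weak base touches only the most acidic C–H.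

**Step 7**
Reactants: 11 5-[4-(benzyloxy)-2-oxo-2H-pyran-6-yl]-6-[(2R)-2-(tert-butyldimethylsilyloxy)-4-(triethylsilyloxy)butyl]-4-phenyl-2H-pyran-2-one
Product: 12 5-[4-(benzyloxy)-2-oxo-2H-pyran-6-yl]-6-[(2R)-2-(tert-butyldimethylsilyloxy)-4-hydroxybutyl]-4-phenyl-2H-pyran-2-one
Conditions: pyridinium p-toluenesulfonate (0.2 equiv), MeOH/CH2Cl2 1:1, 0 °C
Reagents that add atoms: none
Why: Acid-catalysed methanolysis separates the unhindered primary triethylsilyl ether from the bulkier secondary tert-butyldimethylsilyl ether by a wide rate margin and does not disturb either pyrone.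

**Step 8**
Reactants: 12 5-[4-(benzyloxy)-2-oxo-2H-pyran-6-yl]-6-[(2R)-2-(tert-butyldimethylsilyloxy)-4-hydroxybutyl]-4-phenyl-2H-pyran-2-one
Product: 13 (3S)-4-{5-[4-(benzyloxy)-2-oxo-2H-pyran-6-yl]-2-oxo-4-phenyl-2H-pyran-6-yl}-3-(tert-butyldimethylsilyloxy)butanal
Conditions: Dess–Martin periodinane (1.2 equiv), CH2Cl2, 0 °C to rt
Reagents that add atoms: none
Why: Dess–Martin oxidation stops at the aldehyde under nearly neutral conditions, so the β-silyloxy group is not eliminated (the descriptor changes to S only through ligand priorities).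

**Step 9**
Reactants: 14 potassium ethynyltrifluoroborate; 13 (3S)-4-{5-[4-(benzyloxy)-2-oxo-2H-pyran-6-yl]-2-oxo-4-phenyl-2H-pyran-6-yl}-3-(tert-butyldimethylsilyloxy)butanal
Product: 16 potassium trifluoro{(5R)-6-[5-(4-benzyloxy-2-oxo-2H-pyran-6-yl)-2-oxo-4-phenyl-2H-pyran-6-yl]-5-(tert-butyldimethylsilyloxy)-3-hydroxyhex-1-yn-1-yl}borate (both C3 epimers), via lithiated ethynyltrifluoroborate 15 (not isolated)
Conditions: 14 (1.5 equiv), n-BuLi (1.4 equiv), THF, −78 °C, 1 h; then 13, −78 to −40 °C; AcOH quench; acetone extraction, precipitation with Et2O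
Reagents that add atoms: none
Why: 1,2-Addition of a lithium acetylide to an aldehyde, with the tetracoordinate boron surviving C–H deprotonation, is the known entry to propargylic alcohol trifluoroborates; at −78 °C the aldehyde should outrun both pyrone carbonyls, and the uncontrolled carbinol centre is erased in step 10.

**Step 10**
Reactants: 16 potassium trifluoro{(5R)-6-[5-(4-benzyloxy-2-oxo-2H-pyran-6-yl)-2-oxo-4-phenyl-2H-pyran-6-yl]-5-(tert-butyldimethylsilyloxy)-3-hydroxyhex-1-yn-1-yl}borate
Product: 17 potassium trifluoro{(5S)-6-[5-(4-benzyloxy-2-oxo-2H-pyran-6-yl)-2-oxo-4-phenyl-2H-pyran-6-yl]-5-(tert-butyldimethylsilyloxy)-3-oxohex-1-yn-1-yl}borate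
Conditions: activated MnO2 (15 equiv), acetone, rt; filtration, precipitation with Et2O
Reagents that add atoms: none
Why: MnO2 oxidation is selective for the activated propargylic alcohol, is neutral and spares the C–B bond, which is the established way to ynone trifluoroborates, and both epimers converge on one ynone.

**Step 11**
Reactants: 17 potassium trifluoro{(5S)-6-[5-(4-benzyloxy-2-oxo-2H-pyran-6-yl)-2-oxo-4-phenyl-2H-pyran-6-yl]-5-(tert-butyldimethylsilyloxy)-3-oxohex-1-yn-1-yl}borate
Product: 19 potassium {(6S)-4-[4-(benzyloxy)-2-oxo-2H-pyran-6-yl]-6-(tert-butyldimethylsilyloxy)-8-oxo-3-phenyl-5,6,7,8-tetrahydronaphthalen-1-yl}trifluoroborate (boron on tetralone C8), via bridged lactone 18 (not isolated)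
Conditions: dry degassed MeCN (0.01 M), PTFE-lined sealed vessel, 150 °C; evaporation, trituration with Et2O
Reagents that add atoms: none
Why: The ynone triple bond adds across C3 and C6 of the 4-phenyl-2-pyrone in a concerted, asynchronous [4+2] cycloaddition (new bonds C7–C8 and C4a–C8a) to give the 2-oxabicyclo[2.2.2]octadienone 18, which loses CO2 by retro-[4+2] so that ring A becomes aromatic and nothing can revert. The closest known reaction type is the thermal 2-pyrone–alkyne Diels–Alder/decarboxylation, established intramolecularly for tethered alkynes and intermolecularly for alkynylboron dienophiles that deliver arylboron products. Ring B closes as a six-membered carbocycle in the cycloaddition itself, a fused (type 1) intramolecular closure through the tether C4–C3–C2–C1 from diene terminus C4a to alkyne carbon C8a, while ring A is assembled from four pyrone carbons and two alkyne carbons once the lactone bridge departs. No lasting stereocentre is formed, since the two bridgeheads of 18 vanish on aromatisation and C3 lies away from every bond change under neutral conditions. The step needs regiocontrol and a choice between two pyrone dienes: the tether permits only the orientation that places boron on C8, which also matches the polarity (electrophilic ynone β-carbon to nucleophilic pyrone C3), and the outer benzyloxypyrone could be reached only through an eight-membered ring. Dilute dry MeCN keeps the salt in solution, and the glass-free vessel limits protodeboronation and fluoride loss.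

**Step 12**
Reactants: 19 potassium {(6S)-4-[4-(benzyloxy)-2-oxo-2H-pyran-6-yl]-6-(tert-butyldimethylsilyloxy)-8-oxo-3-phenyl-5,6,7,8-tetrahydronaphthalen-1-yl}trifluoroborate
Product: 20 (3S)-5-[4-(benzyloxy)-2-oxo-2H-pyran-6-yl]-3-(tert-butyldimethylsilyloxy)-8-hydroxy-6-phenyl-3,4-dihydronaphthalen-1(2H)-one
Conditions: KHSO5 (1.05 equiv, as 2KHSO5·KHSO4·K2SO4), acetone/H2O, 0 °C to rt, minutes
Reagents that add atoms: potassium peroxymonosulfate, [K+].[O-]S(=O)(=O)OO
Why: ipso-Oxidation of an aryltrifluoroborate by peroxymonosulfate (peroxide on boron, 1,2-aryl shift from B to O, hydrolysis) is a fast known reaction, so the ketone, both heterocycle-derived units and the silyl ether have no time to react.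

**Step 13**
Reactants: 20 (3S)-5-[4-(benzyloxy)-2-oxo-2H-pyran-6-yl]-3-(tert-butyldimethylsilyloxy)-8-hydroxy-6-phenyl-3,4-dihydronaphthalen-1(2H)-one
Product: 21 (3S)-5-[4-(benzyloxy)-2-oxo-2H-pyran-6-yl]-3,8-dihydroxy-6-phenyl-3,4-dihydronaphthalen-1(2H)-one
Conditions: HF·pyridine, excess pyridine, THF, 0 °C to rt, plastic vessel
Reagents that add atoms: none
Why: Fluoride-mediated desilylation buffered with pyridine works close to neutrality and so avoids acid- or base-induced dehydration of the β-hydroxy ketone to a naphthol.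

**Step 14**
Reactants: 21 (3S)-5-[4-(benzyloxy)-2-oxo-2H-pyran-6-yl]-3,8-dihydroxy-6-phenyl-3,4-dihydronaphthalen-1(2H)-one
Product: 22 Wailupemycin F, (3S)-3,8-dihydroxy-5-(4-hydroxy-2-oxo-2H-pyran-6-yl)-6-phenyl-3,4-dihydronaphthalen-1(2H)-one
Conditions: H2 (1 atm), 10% Pd/C, EtOAc, rt; filtration
Reagents that add atoms: none
Why: Catalytic hydrogenolysis of the benzyl vinylogous ester is fast and neutral compared with reduction of the hydrogen-bonded aryl ketone or the pyrone ring, and the sensitive polar product is isolated by filtration and evaporation only.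

**Compound list**
1 | 3-(tert-butyldimethylsilyloxy)glutaric anhydride | CC(C)(C)[Si](C)(C)OC1CC(=O)OC(=O)C1 | starting material
2 | (3R)-3-(tert-butyldimethylsilyloxy)-5-methoxy-5-oxopentanoic acid | COC(=O)C[C@H](O[Si](C)(C)C(C)(C)C)CC(=O)O | intermediate
3 | methyl (3R)-3-(tert-butyldimethylsilyloxy)-5-hydroxypentanoate | COC(=O)C[C@H](O[Si](C)(C)C(C)(C)C)CCO | intermediate
4 | methyl (3R)-3-(tert-butyldimethylsilyloxy)-5-(triethylsilyloxy)pentanoate | COC(=O)C[C@H](O[Si](C)(C)C(C)(C)C)CCO[Si](CC)(CC)CC | intermediate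
5 | 4-hydroxy-6-methyl-2H-pyran-2-one | Cc1cc(O)cc(=O)o1 | starting material
6 | 4-(benzyloxy)-6-methyl-2H-pyran-2-one | Cc1cc(OCc2ccccc2)cc(=O)o1 | intermediate
7 | [4-(benzyloxy)-2-oxo-2H-pyran-6-yl]methyllithium (extended enolate, not isolated) | [Li]Cc1cc(OCc2ccccc2)cc(=O)o1 | intermediate
8 | 4-(benzyloxy)-6-[(4R)-4-(tert-butyldimethylsilyloxy)-2-oxo-6-(triethylsilyloxy)hexyl]-2H-pyran-2-one | O=C(Cc1cc(OCc2ccccc2)cc(=O)o1)C[C@H](O[Si](C)(C)C(C)(C)C)CCO[Si](CC)(CC)CC | intermediate
9 | ethyl 3-phenylpropiolate | CCOC(=O)C#Cc1ccccc1 | starting material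
10 | ethyl (7R)-4-[4-(benzyloxy)-2-oxo-2H-pyran-6-yl]-7-(tert-butyldimethylsilyloxy)-5-oxo-3-phenyl-9-(triethylsilyloxy)non-2-enoate (E/Z and C4 epimers, not isolated) | CCOC(=O)C=C(c1ccccc1)C(c1cc(OCc2ccccc2)cc(=O)o1)C(=O)C[C@H](O[Si](C)(C)C(C)(C)C)CCO[Si](CC)(CC)CC | intermediate
11 | 5-[4-(benzyloxy)-2-oxo-2H-pyran-6-yl]-6-[(2R)-2-(tert-butyldimethylsilyloxy)-4-(triethylsilyloxy)butyl]-4-phenyl-2H-pyran-2-one | O=c1cc(-c2ccccc2)c(-c2cc(OCc3ccccc3)cc(=O)o2)c(C[C@H](O[Si](C)(C)C(C)(C)C)CCO[Si](CC)(CC)CC)o1 | intermediate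
12 | 5-[4-(benzyloxy)-2-oxo-2H-pyran-6-yl]-6-[(2R)-2-(tert-butyldimethylsilyloxy)-4-hydroxybutyl]-4-phenyl-2H-pyran-2-one | O=c1cc(-c2ccccc2)c(-c2cc(OCc3ccccc3)cc(=O)o2)c(C[C@H](O[Si](C)(C)C(C)(C)C)CCO)o1 | intermediate
13 | (3S)-4-{5-[4-(benzyloxy)-2-oxo-2H-pyran-6-yl]-2-oxo-4-phenyl-2H-pyran-6-yl}-3-(tert-butyldimethylsilyloxy)butanal | O=c1cc(-c2ccccc2)c(-c2cc(OCc3ccccc3)cc(=O)o2)c(C[C@H](O[Si](C)(C)C(C)(C)C)CC=O)o1 | intermediate
14 | potassium ethynyltrifluoroborate | C#C[B-](F)(F)F.[K+] | starting material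
15 | potassium (lithioethynyl)trifluoroborate (not isolated) | [Li]C#C[B-](F)(F)F.[K+] | intermediate
16 | potassium trifluoro{(5R)-6-[5-(4-benzyloxy-2-oxo-2H-pyran-6-yl)-2-oxo-4-phenyl-2H-pyran-6-yl]-5-(tert-butyldimethylsilyloxy)-3-hydroxyhex-1-yn-1-yl}borate (C3 epimers) | O=c1cc(-c2ccccc2)c(-c2cc(OCc3ccccc3)cc(=O)o2)c(C[C@H](O[Si](C)(C)C(C)(C)C)CC(O)C#C[B-](F)(F)F)o1.[K+] | intermediate
17 | potassium trifluoro{(5S)-6-[5-(4-benzyloxy-2-oxo-2H-pyran-6-yl)-2-oxo-4-phenyl-2H-pyran-6-yl]-5-(tert-butyldimethylsilyloxy)-3-oxohex-1-yn-1-yl}borate | O=c1cc(-c2ccccc2)c(-c2cc(OCc3ccccc3)cc(=O)o2)c(C[C@H](O[Si](C)(C)C(C)(C)C)CC(=O)C#C[B-](F)(F)F)o1.[K+] | intermediate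
18 | 2-oxabicyclo[2.2.2]octa-5,7-dien-3-one cycloadduct of 17, potassium salt (lactone bridge from C4a to C7, double bonds C5=C6 and C8=C8a, ring B fused at C4a–C8a, 3S, bridgeheads unassigned, not isolated) | O=C1C[C@@H](O[Si](C)(C)C(C)(C)C)CC23OC(=O)C(C(c4ccccc4)=C2c2cc(OCc4ccccc4)cc(=O)o2)C([B-](F)(F)F)=C13.[K+] | intermediate
19 | potassium {(6S)-4-[4-(benzyloxy)-2-oxo-2H-pyran-6-yl]-6-(tert-butyldimethylsilyloxy)-8-oxo-3-phenyl-5,6,7,8-tetrahydronaphthalen-1-yl}trifluoroborate | O=C1C[C@@H](O[Si](C)(C)C(C)(C)C)Cc2c1c([B-](F)(F)F)cc(-c1ccccc1)c2-c1cc(OCc2ccccc2)cc(=O)o1.[K+] | intermediate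
20 | (3S)-5-[4-(benzyloxy)-2-oxo-2H-pyran-6-yl]-3-(tert-butyldimethylsilyloxy)-8-hydroxy-6-phenyl-3,4-dihydronaphthalen-1(2H)-one | O=C1C[C@@H](O[Si](C)(C)C(C)(C)C)Cc2c1c(O)cc(-c1ccccc1)c2-c1cc(OCc2ccccc2)cc(=O)o1 | intermediate
21 | (3S)-5-[4-(benzyloxy)-2-oxo-2H-pyran-6-yl]-3,8-dihydroxy-6-phenyl-3,4-dihydronaphthalen-1(2H)-one | O=C1C[C@@H](O)Cc2c1c(O)cc(-c1ccccc1)c2-c1cc(OCc2ccccc2)cc(=O)o1 | intermediate
22 | Wailupemycin F, (3S)-3,8-dihydroxy-5-(4-hydroxy-2-oxo-2H-pyran-6-yl)-6-phenyl-3,4-dihydronaphthalen-1(2H)-one | O=C1C[C@@H](O)Cc2c1c(O)cc(-c1ccccc1)c2-c1cc(O)cc(=O)o1 | target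

**Count**
Total steps: 14. Longest linear sequence: 13 steps (steps 1–3 and 5–14, from 1 to 22). Step 4 is the only side branch.

**Steps most likely to fail**

Step 11. The temperature needed for cycloaddition may exceed what the borate salt tolerates. Possible failures are protodeboronation, fluoride transfer from boron to silicon, β-elimination of silanol with aromatisation of ring B, and poor solubility of the salt.

The fallback sets out from 17. Me3SiCl (fluoride acceptor), pinacol and 2,6-lutidine in MeCN convert the borate into the neutral ynone pinacol boronate F1. This is the dienophile class for which the thermal pyrone cycloaddition is established. Heating in 1,2-dichlorobenzene at 160–180 °C should give, with loss of CO2, the C8 aryl pinacol boronate F2. KHSO5 in aqueous acetone then oxidises it to 20, where the route is rejoined.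

Step 6. Conjugate addition of the hindered, stabilised carbanion may be sluggish. Prolonged base contact could also cause elimination of the β-silyloxy group, or ring closure through carbon instead of oxygen.

The fallback sets out from 8 and brings in the phenyl group by cross-coupling instead of on the alkynoate.
- Me3SiOTf and Et3N in CH2Cl2 at 0 °C give the conjugated trimethylsilyl enol ether F3.
- Malonyl dichloride in Et2O (−78 °C to rt, 2,6-di-tert-butylpyridine as acid scavenger) acylates at carbon and lactonises at oxygen, giving the central 4-hydroxy-2-pyrone F4. This is the known silyl enol ether–malonyl dichloride pyrone synthesis.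
- Tf2O and pyridine give the pyron-4-yl triflate F5.
- Suzuki coupling with PhB(OH)2, Pd(PPh3)4 and K3PO4 in toluene at 80 °C returns to 11.

Step 9. The basic, heterogeneous dimetallated acetylide may abstract a proton from the acidic C6–CH2 or the aldehyde α-position. It may also attack a pyrone carbonyl instead of adding to the aldehyde.

The fallback sets out from 13 and postpones boron until after arene formation.
- HC≡CMgBr in THF at −78 °C gives the terminal propargylic alcohol F6.
- Dess–Martin oxidation gives the terminal ynone F7.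
- Heating in toluene or 1,2-dichlorobenzene (110–150 °C) effects the same intramolecular pyrone–alkyne cycloaddition with CO2 loss, giving the 8-unsubstituted tetralone F8.
- Carbonyl-directed ortho C–H borylation with [Ir(OMe)(cod)]2, AsPh3 and B2pin2 in octane at 120 °C functionalises the only C–H ortho to the ketone and gives the C8 aryl pinacol boronate F2.
- KHSO5 oxidises it to 20.

**Further compounds**
F1 | step 11 | 5-[4-(benzyloxy)-2-oxo-2H-pyran-6-yl]-6-[(2S)-2-(tert-butyldimethylsilyloxy)-4-oxo-6-(4,4,5,5-tetramethyl-1,3,2-dioxaborolan-2-yl)hex-5-yn-1-yl]-4-phenyl-2H-pyran-2-one | O=c1cc(-c2ccccc2)c(-c2cc(OCc3ccccc3)cc(=O)o2)c(C[C@H](O[Si](C)(C)C(C)(C)C)CC(=O)C#CB2OC(C)(C)C(C)(C)O2)o1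
F2 | step 11 | (3S)-5-[4-(benzyloxy)-2-oxo-2H-pyran-6-yl]-3-(tert-butyldimethylsilyloxy)-6-phenyl-8-(4,4,5,5-tetramethyl-1,3,2-dioxaborolan-2-yl)-3,4-dihydronaphthalen-1(2H)-one | O=C1C[C@@H](O[Si](C)(C)C(C)(C)C)Cc2c1c(B1OC(C)(C)C(C)(C)O1)cc(-c1ccccc1)c2-c1cc(OCc2ccccc2)cc(=O)o1
F3 | step 6 | 4-(benzyloxy)-6-[(4R)-4-(tert-butyldimethylsilyloxy)-6-(triethylsilyloxy)-2-(trimethylsilyloxy)hex-1-en-1-yl]-2H-pyran-2-one | C[Si](C)(C)OC(=Cc1cc(OCc2ccccc2)cc(=O)o1)C[C@H](O[Si](C)(C)C(C)(C)C)CCO[Si](CC)(CC)CC
F4 | step 6 | 5-[4-(benzyloxy)-2-oxo-2H-pyran-6-yl]-6-[(2R)-2-(tert-butyldimethylsilyloxy)-4-(triethylsilyloxy)butyl]-4-hydroxy-2H-pyran-2-one | O=c1cc(O)c(-c2cc(OCc3ccccc3)cc(=O)o2)c(C[C@H](O[Si](C)(C)C(C)(C)C)CCO[Si](CC)(CC)CC)o1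
F5 | step 6 | 5-[4-(benzyloxy)-2-oxo-2H-pyran-6-yl]-6-[(2R)-2-(tert-butyldimethylsilyloxy)-4-(triethylsilyloxy)butyl]-2-oxo-2H-pyran-4-yl trifluoromethanesulfonate | O=c1cc(OS(=O)(=O)C(F)(F)F)c(-c2cc(OCc3ccccc3)cc(=O)o2)c(C[C@H](O[Si](C)(C)C(C)(C)C)CCO[Si](CC)(CC)CC)o1
F6 | step 9 | 5-[4-(benzyloxy)-2-oxo-2H-pyran-6-yl]-6-[(2R)-2-(tert-butyldimethylsilyloxy)-4-hydroxyhex-5-yn-1-yl]-4-phenyl-2H-pyran-2-one (C4 epimers) | O=c1cc(-c2ccccc2)c(-c2cc(OCc3ccccc3)cc(=O)o2)c(C[C@H](O[Si](C)(C)C(C)(C)C)CC(O)C#C)o1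
F7 | step 9 | 5-[4-(benzyloxy)-2-oxo-2H-pyran-6-yl]-6-[(2S)-2-(tert-butyldimethylsilyloxy)-4-oxohex-5-yn-1-yl]-4-phenyl-2H-pyran-2-one | O=c1cc(-c2ccccc2)c(-c2cc(OCc3ccccc3)cc(=O)o2)c(C[C@H](O[Si](C)(C)C(C)(C)C)CC(=O)C#C)o1
F8 | step 9 | (3S)-5-[4-(benzyloxy)-2-oxo-2H-pyran-6-yl]-3-(tert-butyldimethylsilyloxy)-6-phenyl-3,4-dihydronaphthalen-1(2H)-one | O=C1C[C@@H](O[Si](C)(C)C(C)(C)C)Cc2c1ccc(-c1ccccc1)c2-c1cc(OCc2ccccc2)cc(=O)o1
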